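**Retrosynthetic overview**
- Target 11 ⇒ C4–C8 bond: quinone monoketal 5, ionised to its 4-methoxy oxocarbenium ion (a vinylogous enolonium ion, i.e. the para carbon of a phenol used as an electrophile), plus alkenylboronic acid 10 under chiral hydroxy-acid/Yb(OTf)3 catalysis. This single step sets the C4 stereocentre and delivers 11.
- 5 ⇐ oxidative dearomatisation (PhI(OAc)2, MeOH) of phenol 4 ⇐ Suzuki coupling of bromophenol 2 with (E)-propenylboronic acid 3 ⇐ bromination of 3,4-dimethoxyphenol 1.
- 10 ⇐ CuCl-catalysed syn borylation/protonation of alkyne 8 and pinacol cleavage ⇐ Sonogashira coupling of 4-iodoveratrole 6 with propyne 7.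
- Rings: none is built. Both six-membered rings are bought as arenes; the dienone ring is unmasked in step 3 and the quaternary centre is made on it in step 6.

Assumption: the (2R,3R)-hydroxy-acid catalyst is taken to give (4S)-11; if the sense of induction proves opposite, the (2S,3S)-catalyst is used with no other change.

**Step 1**
Reactants: 1 3,4-dimethoxyphenol
Product: 2 2-bromo-4,5-dimethoxyphenol
Conditions: NBS (1.0 equiv), MeCN, −10 → 0 °C, 1 h
Reagents that add atoms: N-bromosuccinimide, O=C1CCC(=O)N1Br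
Why: Electrophilic aromatic bromination goes to C6 of 1, the only unhindered site that is both ortho to OH and para to a methoxy group.

**Step 2**
Reactants: 2 2-bromo-4,5-dimethoxyphenol; 3 (E)-prop-1-en-1-ylboronic acid
Product: 4 4,5-dimethoxy-2-[(E)-prop-1-en-1-yl]phenol
Conditions: Pd(dppf)Cl2 (3 mol%), K2CO3 (3 equiv), 1,4-dioxane/H2O 4:1, 80 °C, degassed
Reagents that add atoms: none
Why: Suzuki–Miyaura coupling tolerates the free phenol and transfers the alkenyl group with retention of the (E) geometry.

**Step 3**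
Reactants: 4 4,5-dimethoxy-2-[(E)-prop-1-en-1-yl]phenol
Product: 5 4,4,5-trimethoxy-2-[(E)-prop-1-en-1-yl]cyclohexa-2,5-dien-1-one
Conditions: PhI(OAc)2 (1.05 equiv), MeOH, 0 °C, 15 min; NaHCO3 work-up
Reagents that add atoms: methanol, CO
Why: Hypervalent-iodine oxidative dearomatisation gives a phenoxenium ion stabilised by the para methoxy group, which methanol traps at C4 to give the quinone monoketal.

**Step 4**
Reactants: 6 4-iodo-1,2-dimethoxybenzene; 7 propyne
Product: 8 1,2-dimethoxy-4-(prop-1-yn-1-yl)benzene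
Conditions: Pd(PPh3)2Cl2 (2 mol%), CuI (4 mol%), Et3N, THF, propyne (2 equiv, 1 M in THF), rt, sealed vessel
Reagents that add atoms: none
Why: Sonogashira coupling of an aryl iodide with a terminal alkyne.

**Step 5**
Reactants: 8 1,2-dimethoxy-4-(prop-1-yn-1-yl)benzene
Product: 10 [(Z)-1-(3,4-dimethoxyphenyl)prop-1-en-2-yl]boronic acid, via pinacol boronate 9 (not isolated)
Conditions: CuCl (5 mol%), P(p-tol)3 (6 mol%), NaOtBu (10 mol%), B2pin2 (1.1 equiv), MeOH (2 equiv), THF, rt; then NaIO4 (3 equiv), NH4OAc (3 equiv), acetone/H2O, rt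
Reagents that add atoms: bis(pinacolato)diboron, CC1(C)OB(OC1(C)C)B1OC(C)(C)C(C)(C)O1; water, O
Why: Copper-catalysed formal hydroboration (syn borylcupration with copper on the benzylic carbon, then protonation by MeOH) puts boron on the methyl-bearing carbon trans to the aryl group, and NaIO4 then cleaves the pinacol ester oxidatively without touching the alkene.

**Step 6**
Reactants: 5 4,4,5-trimethoxy-2-[(E)-prop-1-en-1-yl]cyclohexa-2,5-dien-1-one; 10 [(Z)-1-(3,4-dimethoxyphenyl)prop-1-en-2-yl]boronic acid
Product: 11 (4S)-4-[(E)-1-(3,4-dimethoxyphenyl)prop-1-en-2-yl]-4,5-dimethoxy-2-[(E)-prop-1-en-1-yl]cyclohexa-2,5-dien-1-one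
Conditions: 10 (1.5 equiv), (2R,3R)-4-(dibenzylamino)-2,3-dihydroxy-4-oxobutanoic acid (10 mol%), Yb(OTf)3 (5 mol%), 4 Å MS, EtOAc, −40 → −10 °C; cold NaHCO3 quench; Et3N-deactivated silica
Reagents that add atoms: none
Why: Proposed new method: the chiral α-hydroxy acid condenses with 10 to a chiral alkenyl acyloxy-dioxaborolanone, a strong boron Lewis acid that, helped by Yb(OTf)3, pulls one ketal methoxide off C4 of 5 to give a contact ion pair of the 4-methoxy oxocarbenium ion (a vinylogous enolonium ion: the para carbon of the parent phenol, innately nucleophilic, now electrophilic) and the chiral alkenyl(methoxy)borate; the borate, held over C4 by the oxygen it has just abstracted, transfers its alkenyl carbon (the innately nucleophilic β-carbon of an electron-rich styrene) to C4 irreversibly and with retention of alkene geometry, so the kinetic ipso adduct is locked in, whereas the C2/C6 attack known for free π-nucleophiles on such cations is attributed to reversible ipso addition; the chiral borate distinguishes the two faces of the planar cation (C3–H/propenyl edge against C5–OMe edge) and sets C4 as (S); closest known reaction types are chiral hydroxy-acid/lanthanide-triflate-catalysed enantioselective alkenylboronate additions to chromene acetals, ion-pair couplings of organoboron ate complexes with acetals, and Petasis-type alkenyl transfer.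

**Compound list**
1 | 3,4-dimethoxyphenol | COc1ccc(O)cc1OC | starting material
2 | 2-bromo-4,5-dimethoxyphenol | COc1cc(O)c(Br)cc1OC | intermediate
3 | (E)-prop-1-en-1-ylboronic acid | C/C=C/B(O)O | starting material
4 | 4,5-dimethoxy-2-[(E)-prop-1-en-1-yl]phenol | C/C=C/c1cc(OC)c(OC)cc1O | intermediate
5 | 4,4,5-trimethoxy-2-[(E)-prop-1-en-1-yl]cyclohexa-2,5-dien-1-one | C/C=C/C1=CC(OC)(OC)C(OC)=CC1=O | intermediate
6 | 4-iodo-1,2-dimethoxybenzene | COc1ccc(I)cc1OC | starting material
7 | propyne | CC#C | starting material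
8 | 1,2-dimethoxy-4-(prop-1-yn-1-yl)benzene | CC#Cc1ccc(OC)c(OC)c1 | intermediate
9 | 2-[(Z)-1-(3,4-dimethoxyphenyl)prop-1-en-2-yl]-4,4,5,5-tetramethyl-1,3,2-dioxaborolane | CC1(C)OB(/C(C)=C/c2ccc(OC)c(OC)c2)OC1(C)C | intermediate
10 | [(Z)-1-(3,4-dimethoxyphenyl)prop-1-en-2-yl]boronic acid | OB(O)/C(C)=C/c1ccc(OC)c(OC)c1 | intermediate
11 | (4S)-4-[(E)-1-(3,4-dimethoxyphenyl)prop-1-en-2-yl]-4,5-dimethoxy-2-[(E)-prop-1-en-1-yl]cyclohexa-2,5-dien-1-one | C/C=C/C1=C[C@](OC)(/C(C)=C/c2ccc(OC)c(OC)c2)C(OC)=CC1=O | target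

**Totals**
Total steps: 6. Longest linear sequence: 4 (steps 1, 2, 3, 6); the other branch is steps 4, 5, 6.

**Steps most likely to fail, with fallbacks**

1. Step 6, the ketal alkenylation. The alkenyl group may go to C6 or C2 instead of C4, the ketal may hydrolyse to the quinone instead of ionising, the ee may be low, and the product can re-ionise at C4 if left with acid. The fallback sets out from 5 and 10 and comes back at 11.
 - 5 is hydrolysed (aqueous oxalic acid, THF, 0 °C) to the quinone 2-methoxy-5-[(E)-prop-1-en-1-yl]cyclohexa-2,5-diene-1,4-dione F1.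
 - 10 is converted with retention (N-iodosuccinimide, MeCN, 0 °C, dark) into the vinyl iodide 4-[(E)-2-iodoprop-1-en-1-yl]-1,2-dimethoxybenzene F2.
 - Iodine–lithium exchange (t-BuLi, THF, −78 °C) gives [(Z)-1-(3,4-dimethoxyphenyl)prop-1-en-2-yl]lithium F3.
 - F3 adds 1,2 to the ketone-like carbonyl of F1 (the one next to the methoxy-bearing carbon; the other carbonyl is a vinylogous ester) to give lithium 1-[(E)-1-(3,4-dimethoxyphenyl)prop-1-en-2-yl]-2-methoxy-4-oxo-5-[(E)-prop-1-en-1-yl]cyclohexa-2,5-dien-1-olate F4.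
 - F4 is methylated in the same flask (MeOTf, −78 → 0 °C) to racemic 4-[(E)-1-(3,4-dimethoxyphenyl)prop-1-en-2-yl]-4,5-dimethoxy-2-[(E)-prop-1-en-1-yl]cyclohexa-2,5-dien-1-one F5.
 - F5 is resolved by preparative chromatography on a chiral stationary phase to give 11.
 
 In this fallback the regiochemistry rests on carbonyl addition and the enantiomer on resolution.

2. Step 5, borylation and pinacol cleavage in one flask. The free boronic acid may protodeboronate, or the periodate cleavage of the crude mixture may be incomplete. The fallback sets out from 9 and comes back at 10. 9 is isolated by chromatography and treated with KHF2 (aqueous MeOH, rt) to give crystalline potassium trifluoro[(Z)-1-(3,4-dimethoxyphenyl)prop-1-en-2-yl]borate F6, which is recrystallised. F6 is hydrolysed with Me3SiCl/H2O in MeCN to 10 just before use.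

3. Step 3, oxidation of a phenol that carries an electron-rich propenyl group. Attack on the propenyl side chain or oligomerisation could compete. The fallback sets out from 2 and comes back at 5. Bromophenol 2 is oxidised first (PhI(OAc)2, MeOH, 0 °C) to 2-bromo-4,4,5-trimethoxycyclohexa-2,5-dien-1-one F7. The α-bromo dienone F7 is then coupled with 3 (Pd(PPh3)4, K2CO3, THF/H2O, 40 °C) to give 5, so the propenyl group never meets the oxidant.

**Further compounds**
F1 | step 6 | 2-methoxy-5-[(E)-prop-1-en-1-yl]cyclohexa-2,5-diene-1,4-dione | C/C=C/C1=CC(=O)C(OC)=CC1=O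
F2 | step 6 | 4-[(E)-2-iodoprop-1-en-1-yl]-1,2-dimethoxybenzene | I/C(C)=C/c1ccc(OC)c(OC)c1
F3 | step 6 | [(Z)-1-(3,4-dimethoxyphenyl)prop-1-en-2-yl]lithium | [Li]/C(C)=C/c1ccc(OC)c(OC)c1
F4 | step 6 | lithium 1-[(E)-1-(3,4-dimethoxyphenyl)prop-1-en-2-yl]-2-methoxy-4-oxo-5-[(E)-prop-1-en-1-yl]cyclohexa-2,5-dien-1-olate (racemic) | [Li+].C/C=C/C1=CC([O-])(/C(C)=C/c2ccc(OC)c(OC)c2)C(OC)=CC1=O
F5 | step 6 | racemic 4-[(E)-1-(3,4-dimethoxyphenyl)prop-1-en-2-yl]-4,5-dimethoxy-2-[(E)-prop-1-en-1-yl]cyclohexa-2,5-dien-1-one | C/C=C/C1=CC(OC)(/C(C)=C/c2ccc(OC)c(OC)c2)C(OC)=CC1=O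
F6 | step 5 | potassium trifluoro[(Z)-1-(3,4-dimethoxyphenyl)prop-1-en-2-yl]borate | [K+].F[B-](F)(F)/C(C)=C/c1ccc(OC)c(OC)c1
F7 | step 3 | 2-bromo-4,4,5-trimethoxycyclohexa-2,5-dien-1-one | COC1=CC(=O)C(Br)=CC1(OC)OC
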